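**Compound numbering used throughout**

1 2,4,6-trihydroxybenzaldehyde; 2 bis-MOM salicylaldehyde; 3 1-bromo-3-methylbut-2-ene; 4 aryl prenyl ether; 5 ortho-dienone (transient); 6 C-allylated salicylaldehyde; 7 ethyl bromoacetate; 8 aryloxyacetate (transient); 9 dihydrobenzofuranol (transient); 10 benzofuran-2-carboxylate; 11 pentane-2,4-dione; 12 8-methylnon-7-ene-2,4-dione; 13 triketone; 14 aldol adduct (transient); 15 prenylated resorcinol; 16 tetraphenol (transient); 17 target. Full names and SMILES are in the compound list.

## Analysis of the target

The target is a 2-arylbenzofuran. The benzofuran (ring A benzene, ring B furan) carries hydroxyls on C4 and C6 and a 2-methylbut-3-en-2-yl (reverse prenyl) group on C7, and its C2 is bonded to C5 of a 7-hydroxy-2,2-dimethylchroman (ring C benzene, ring D pyran). There is no stereocentre, so the problem is one of regiochemistry on two electron-rich arenes. Ring A is a phloroglucinol-type ring with a tertiary allylic substituent next to a phenol: it is easily oxidised, acid can cyclise, shift or cleave that substituent, and its terminal alkene excludes hydrogenolysis and most late electrophilic alkene chemistry. Ring C is the harder half: it is 1,2,3,5-tetrasubstituted, the bond to the benzofuran on C5 sits next to the alkyl carbon C4a, and the pyran must be fused on the side of the resorcinol that faces the aryl group. Direct prenylation or chroman annulation of a 5-arylresorcinol would be expected to favour the carbon between the two oxygens or to give mixtures. The plan rests on the fact that ring C (C4a, C5, C6, C7, C8, C8a) has oxygen on C7 and C8a and carbon substituents on the adjacent C4a and C5, which is the pattern a 1,3,5-triketone gives when it folds by aldol condensation. Building ring C from such a chain sets its substitution pattern and the bond to the benzofuran in one operation, and leaves the pyran closure unambiguous because only the C8a hydroxyl adjoins the C4a side chain.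

## Retrosynthetic reasoning

**17 to 15.** The pyran bond O1–C2 of ring D is cut and the two ring A hydroxyls are masked as methoxymethyl ethers. Cutting at the gem-dimethyl carbon reveals a 3-methylbut-2-enyl chain on C4a and a free hydroxyl on C8a, that is resorcinol 15; any other pyran bond would have to be made by substitution on the arene. The forward reaction must add the C8a hydroxyl across the trisubstituted alkene in the Markovnikov sense and cleave both acetals without engaging the monosubstituted alkene on ring A; the tetraphenol 16 is the expected intermediate.

**15 to 13 (key disconnection).** Ring C is opened at C4a–C5, and C5, C7 and C8a are returned to the carbonyl level, which leads through the aldol adduct 14 to the open-chain triketone 13. This is the only ring bond whose cleavage maps all six ring carbons and both oxygens onto a linear polyketone: C5 is the one carbon that can have been an aryl ketone and C4a the α-carbon of the terminal ketone. The gain is that the crowded arene and the inter-ring bond become an acyclic chain with one foldable mode. The forward reaction must make the enolate carbon next to the terminal ketone add to the benzofuranyl ketone and then aromatise by dehydration.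

**13 to 10 and 12.** The chain is cut between the aroyl carbon (future C5) and the neighbouring methylene (future C6). This is the acylation of the dianion of diketone 12 by ester 10. It divides 13 into the complete benzofuran and the complete aliphatic chain and needs no carbonyl protection. The forward reaction requires the second deprotonation of 12 to take place at its methyl terminus.

**12 to 11 and 3.** The C5–C6 bond of 12 is cut, which corresponds to terminal alkylation of the dianion of 11 with bromide 3. This takes one step and avoids the methyl-versus-methylene question that a crossed ester condensation of a methyl ketone would raise; bromide 3 is needed elsewhere in the route in any case.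

**10 to 6 and 7.** Ring B is cut at O1–C2 and C2–C3. Salicylaldehyde 6 supplies O1 and C3 (its formyl carbon) and bromo ester 7 supplies C2 with the ester already attached, through the transient 8 and 9. The ester on C2 is exactly the acyl donor the previous disconnection calls for.

**6 to 4, then 2, 1 and 3.** The bond from the arene carbon (future benzofuran C7) to the quaternary allylic carbon is cut as a Claisen retron: a 2-methylbut-3-en-2-yl group next to a free phenol is what a 3-methylbut-2-enyl aryl ether gives on [3,3] rearrangement, through dienone 5. Ether 4 comes from O-alkylation of 2 with 3, and 2 from 1 by protecting the two hydroxyls that are not chelated to the formyl group. The oxygen that carries the allyl group is the one that later becomes the furan oxygen, so the rearrangement unmasks precisely the phenol needed for the annulation.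

## Alternatives that were turned down

**Alternative 1:** The disconnection is the furan bond C3–C3a, with the ether oxygen O1 already joined to the future C2. In the forward key step acid activates the aldehyde of the α-aryloxy aldehyde A2, ring A attacks through its only free position ortho to the ether oxygen (the other is blocked by the tertiary allylic group), and dehydration aromatises ring B to give the trisilyl ether A1.
- For: it unites two complete aromatic halves, the regiochemistry of the closure is certain, and the last step would be a fluoride desilylation. That end is gentler than the acidic final step of the chosen route, and on this point alternative 1 is the stronger plan.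
- Against: A2 is a fragile, enolisable aldehyde. Its assembly requires O-alkylation of a phenol flanked by a quaternary carbon with a secondary benzylic electrophile. The cyclodehydration needs a strong Brønsted or Lewis acid exactly where the molecule is weakest, on an electron-rich ring A carrying the tertiary allylic group and acid-labile aryl silyl ethers. The 1,2,3,5-pattern of ring C is not addressed at all and would have to come from arene substitution.
- Comparison: the chosen route forms its strategic bond under base and takes ring C's pattern from a chain; alternative 1 would need two fragments of five to six steps each before the union.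

**Alternative 2:** The disconnection is the aryl carbon–oxygen bond O1–C8a of the chroman inside an isolated ring C/ring D fragment, with the inter-ring bond left for a later cross-coupling. In the forward key step the tertiary alkoxide of dibromide A4 displaces one of two equivalent bromides under palladium or copper catalysis and gives bromochroman A3.
- For: symmetry guarantees the regiochemistry. The alkoxide has no hydrogen on its carbinol carbon, so the usual β-hydride elimination is closed. Every later step (metalation of a benzofuran at C2, cross-coupling, desilylation) is modular and well behaved. In step-by-step predictability alternative 2 is stronger than the chosen route.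
- Against: the key step builds only ring D of one fragment. The reverse-prenylated benzofuran still needs the four steps used here plus conversion into a 2-metallated partner, and 2-benzofuranylboron reagents protodeboronate easily. The coupling site is ortho to the C4 methylene, and two transition-metal steps are required.
- Comparison: the chosen route offers the same certainty for the pyran, since only one hydroxyl adjoins the side chain, needs no metal, and forms the inter-ring bond while it constructs ring C, in roughly half the number of operations.

**Alternative 3:** The disconnection is C4–C5 of ring A, which is grown last onto a 2,3,5-trisubstituted furan. In the forward key step base generates the methyl ketone enolate of keto ester A6, which attacks the ester on the furan 3-position in a Dieckmann-type closure; the ring tautomerises to the 4,6-diol A5.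
- For: it is as biomimetic as the chosen plan. The tertiary allylic group sits on an sp3 carbon before aromatisation, so no aromatic Claisen rearrangement with its ortho/para question is needed; that is a real advantage over the chosen route. The product is one fluoride deprotection from the target.
- Against: A6 is the real difficulty. It is a furan bearing a methine flanked by a quaternary carbon, a ketone and the heteroarene. That methine is more acidic than the methyl group that has to react. The chroman with its hard substitution pattern must still be made separately and attached to the furan. The free, oxidisable diol is released under base.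
- Comparison: the chosen route spends its biomimetic step on the harder ring C and obtains ring A from a commodity aldehyde in four steps.

Key step: step 7

Assumption: LiN(i-Pr)2 is used as a commercial solution, and in step 8 acetal cleavage is taken to precede pyran closure; the opposite order would lead to the same product.

## Route

Step 1
Reactants: 1 2,4,6-trihydroxybenzaldehyde
Product: 2 2-hydroxy-4,6-bis(methoxymethoxy)benzaldehyde
Conditions: MOMCl (2.1 equiv), i-Pr2NEt, CH2Cl2, 0 °C → rt
Reagents that add atoms: chloromethyl methyl ether (MOMCl), COCCl
Why: Phenol O-alkylation by an α-chloro ether; the hydroxyl that stays hydrogen-bonded to the formyl oxygen is the least nucleophilic, so two equivalents of reagent should stop at the bis-acetal with the chelated phenol free.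

Step 2
Reactants: 2 2-hydroxy-4,6-bis(methoxymethoxy)benzaldehyde; 3 1-bromo-3-methylbut-2-ene
Product: 4 2,4-bis(methoxymethoxy)-6-(3-methylbut-2-enyloxy)benzaldehyde
Conditions: K2CO3, DMF, 50 °C
Reagents that add atoms: none
Why: Williamson ether synthesis by SN2 displacement at the primary allylic bromide; K2CO3 in DMF breaks the chelate and the phenoxide oxygen should be alkylated in preference to ring carbon.

Step 3
Reactants: 4 2,4-bis(methoxymethoxy)-6-(3-methylbut-2-enyloxy)benzaldehyde
Product: 6 2-hydroxy-4,6-bis(methoxymethoxy)-3-(2-methylbut-3-en-2-yl)benzaldehyde, via ortho-dienone 5 (not isolated)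
Conditions: PhNEt2, 190 °C, Ar
Reagents that add atoms: none
Why: Aromatic Claisen rearrangement: the [3,3] shift can only reach the one unsubstituted ortho carbon and inverts the allyl unit, turning the O-bound 3-methylbut-2-enyl group into the C-bound 2-methylbut-3-en-2-yl group; the basic amine solvent speeds enolisation of dienone 5 so that a second (Cope) shift to the para carbon is outrun, and the new phenol is held in a chelate by the formyl group, which disfavours further thermal isomerisation.

Step 4
Reactants: 6 2-hydroxy-4,6-bis(methoxymethoxy)-3-(2-methylbut-3-en-2-yl)benzaldehyde; 7 ethyl bromoacetate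
Product: 10 ethyl 4,6-bis(methoxymethoxy)-7-(2-methylbut-3-en-2-yl)benzofuran-2-carboxylate, via aryloxyacetate 8 (not isolated), via dihydrobenzofuranol 9 (not isolated)
Conditions: K2CO3, DMF, 60 °C then 110 °C
Reagents that add atoms: none
Why: Rap–Stoermer-type benzofuran annulation: O-alkylation of the phenoxide by the α-bromo ester, 5-exo-trig aldol addition of the ester enolate to the neighbouring formyl group and E1cB dehydration, driven by formation of the aromatic furan; the acetals and the terminal alkene are inert to carbonate.

Step 5
Reactants: 11 pentane-2,4-dione; 3 1-bromo-3-methylbut-2-ene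
Product: 12 8-methylnon-7-ene-2,4-dione
Conditions: LiN(i-Pr)2 (2.1 equiv), THF, −78 → 0 °C; then 3, 0 °C; cold 1 M HCl
Reagents that add atoms: none
Why: Terminal alkylation of a β-diketone dianion: the carbanion formed in the second deprotonation is far more nucleophilic than the delocalised central enolate, so SN2 attack on the allylic bromide should occur only at the methyl terminus and give the linear chain.

Step 6
Reactants: 12 8-methylnon-7-ene-2,4-dione; 10 ethyl 4,6-bis(methoxymethoxy)-7-(2-methylbut-3-en-2-yl)benzofuran-2-carboxylate
Product: 13 1-[4,6-bis(methoxymethoxy)-7-(2-methylbut-3-en-2-yl)benzofuran-2-yl]-9-methyldec-8-ene-1,3,5-trione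
Conditions: 12 (2.2 equiv), LiN(i-Pr)2 (4.5 equiv), THF, −78 → 0 °C; then 10, 0 °C → rt; 1 M HCl to pH 5, 0 °C
Reagents that add atoms: none
Why: Claisen-type acylation of a 1,3-diketone dianion by an ester, a standard entry to 1,3,5-triketones; the second proton should be removed kinetically from the unhindered methyl of 12 rather than from its C5 methylene, the terminal carbanion adds to the ester carbonyl with loss of ethoxide, and the excess dianion absorbs the acidic proton of the product.

Step 7
Reactants: 13 1-[4,6-bis(methoxymethoxy)-7-(2-methylbut-3-en-2-yl)benzofuran-2-yl]-9-methyldec-8-ene-1,3,5-trione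
Product: 15 5-[4,6-bis(methoxymethoxy)-7-(2-methylbut-3-en-2-yl)benzofuran-2-yl]-4-(3-methylbut-2-enyl)benzene-1,3-diol, via aldol adduct 14 (not isolated)
Conditions: KOH (1 M aq), MeOH, Ar, rt → 40 °C; then 1 M HCl to pH 5, 0 °C
Reagents that add atoms: none
Why: Intramolecular aldol condensation of a 1,3,5-triketone (polyketide-type benzannulation), the closest known cases being the hydroxide-mediated conversion of heptane-2,4,6-trione into orcinol and the aldol closure of aryl-terminated 3,5,7-triketo acids onto their aryl ketone. In aqueous KOH the triketone is present as its enolates; the enolate carbon C6 of the chain, α to the C5 carbonyl, adds to the benzofuranyl ketone carbon C1 and forms the C4a–C5 bond of ring C in a 6-(enolendo)-exo-trig closure that gives the β-hydroxy diketone 14. E1cB loss of hydroxide from 14 and enolisation of the two remaining carbonyls deliver the resorcinol, and this aromatisation makes the sequence irreversible. No stereocentre survives, because the two centres of 14 are erased on aromatisation. The step needs carbon–carbon closure to beat oxygen–carbon closure to a 4-pyranone and to beat hydroxide cleavage of the polyketone; the first is secured by the basic medium, in which hemiketal formation is reversible and its dehydration is not promoted, the second by working near room temperature, where the polyketone is shielded as its anion. Regiochemistry is fixed by the substrate, since the aryl ketone has no α-hydrogen on its far side and every other enolate–carbonyl pairing would close a four-membered ring. The acetals, the trisubstituted alkene and the 2-methylbut-3-en-2-yl group are all inert to aqueous base.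

Step 8
Reactants: 15 5-[4,6-bis(methoxymethoxy)-7-(2-methylbut-3-en-2-yl)benzofuran-2-yl]-4-(3-methylbut-2-enyl)benzene-1,3-diol
Product: 17 2-(7-hydroxy-2,2-dimethylchroman-5-yl)-7-(2-methylbut-3-en-2-yl)benzofuran-4,6-diol, via tetraphenol 16 (not isolated)
Conditions: HCl (2 M in MeOH), Ar, rt then 50 °C
Reagents that add atoms: none
Why: Acid-catalysed acetal methanolysis frees the two ring A phenols, and Markovnikov protonation of the trisubstituted alkene gives a tertiary cation that is captured by the only neighbouring hydroxyl (on C8a) in a 6-endo closure to the 2,2-dimethylchroman (intramolecular hydroalkoxylation); the monosubstituted alkene on ring A would have to pass through a secondary cation and should react far more slowly.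

## Compound list

1 | 2,4,6-trihydroxybenzaldehyde | O=Cc1c(O)cc(O)cc1O | starting material
2 | 2-hydroxy-4,6-bis(methoxymethoxy)benzaldehyde | O=Cc1c(O)cc(OCOC)cc1OCOC | intermediate
3 | 1-bromo-3-methylbut-2-ene | CC(C)=CCBr | starting material
4 | 2,4-bis(methoxymethoxy)-6-(3-methylbut-2-enyloxy)benzaldehyde | O=Cc1c(OCC=C(C)C)cc(OCOC)cc1OCOC | intermediate
5 | 2-formyl-3,5-bis(methoxymethoxy)-6-(2-methylbut-3-en-2-yl)cyclohexa-2,4-dien-1-one (racemic, transient) | O=CC1=C(OCOC)C=C(OCOC)C(C(C)(C)C=C)C1=O | intermediate
6 | 2-hydroxy-4,6-bis(methoxymethoxy)-3-(2-methylbut-3-en-2-yl)benzaldehyde | O=Cc1c(O)c(C(C)(C)C=C)c(OCOC)cc1OCOC | intermediate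
7 | ethyl bromoacetate | CCOC(=O)CBr | starting material
8 | ethyl 2-[2-formyl-3,5-bis(methoxymethoxy)-6-(2-methylbut-3-en-2-yl)phenoxy]acetate (transient) | CCOC(=O)COc1c(C=O)c(OCOC)cc(OCOC)c1C(C)(C)C=C | intermediate
9 | ethyl 3-hydroxy-4,6-bis(methoxymethoxy)-7-(2-methylbut-3-en-2-yl)-2,3-dihydrobenzofuran-2-carboxylate (racemic mixture of diastereomers, transient) | CCOC(=O)C1Oc2c(C(C)(C)C=C)c(OCOC)cc(OCOC)c2C1O | intermediate
10 | ethyl 4,6-bis(methoxymethoxy)-7-(2-methylbut-3-en-2-yl)benzofuran-2-carboxylate | CCOC(=O)c1cc2c(OCOC)cc(OCOC)c(C(C)(C)C=C)c2o1 | intermediate
11 | pentane-2,4-dione | CC(=O)CC(C)=O | starting material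
12 | 8-methylnon-7-ene-2,4-dione | CC(=O)CC(=O)CCC=C(C)C | intermediate
13 | 1-[4,6-bis(methoxymethoxy)-7-(2-methylbut-3-en-2-yl)benzofuran-2-yl]-9-methyldec-8-ene-1,3,5-trione | C=CC(C)(C)c1c(OCOC)cc(OCOC)c2cc(C(=O)CC(=O)CC(=O)CCC=C(C)C)oc12 | intermediate
14 | 5-[4,6-bis(methoxymethoxy)-7-(2-methylbut-3-en-2-yl)benzofuran-2-yl]-5-hydroxy-4-(3-methylbut-2-enyl)cyclohexane-1,3-dione (racemic mixture of diastereomers, transient) | C=CC(C)(C)c1c(OCOC)cc(OCOC)c2cc(C3(O)CC(=O)CC(=O)C3CC=C(C)C)oc12 | intermediate
15 | 5-[4,6-bis(methoxymethoxy)-7-(2-methylbut-3-en-2-yl)benzofuran-2-yl]-4-(3-methylbut-2-enyl)benzene-1,3-diol | C=CC(C)(C)c1c(OCOC)cc(OCOC)c2cc(-c3cc(O)cc(O)c3CC=C(C)C)oc12 | intermediate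
16 | 2-[3,5-dihydroxy-2-(3-methylbut-2-enyl)phenyl]-7-(2-methylbut-3-en-2-yl)benzofuran-4,6-diol (transient) | C=CC(C)(C)c1c(O)cc(O)c2cc(-c3cc(O)cc(O)c3CC=C(C)C)oc12 | intermediate
17 | 2-(7-hydroxy-2,2-dimethylchroman-5-yl)-7-(2-methylbut-3-en-2-yl)benzofuran-4,6-diol (CNP0300714.0, no stereocentre) | C=CC(C)(C)c1c(O)cc(O)c2cc(-c3cc(O)cc4c3CCC(C)(C)O4)oc12 | target

## Step count and least certain steps

Total step count: 8. Longest linear sequence: 7 steps (steps 1, 2, 3, 4, 6, 7, 8); step 5 is a one-step side branch.

**Step 7 (key step).** The aldol addition may fail to compete with hydroxide cleavage of the polyketone (retro-Claisen fragmentation) or with dehydrative oxygen–carbon closure, because the electrophile is a conjugated heteroaryl ketone partly tied up as a diketonate and the nucleophilic carbon is a substituted methylene. The fallback closes the same ring through the complementary fold, in which an unhindered methyl group is the nucleophile. It sets out from ester 10. Crossed Claisen condensation of 10 with the lithium enolate of acetone (LiN(i-Pr)2, THF, −78 °C → rt) should give 1-[4,6-bis(methoxymethoxy)-7-(2-methylbut-3-en-2-yl)benzofuran-2-yl]butane-1,3-dione F1. C-alkylation of F1 with bromide 3 (K2CO3, acetone, reflux) should place the side chain on the central carbon and give 1-[4,6-bis(methoxymethoxy)-7-(2-methylbut-3-en-2-yl)benzofuran-2-yl]-2-(3-methylbut-2-enyl)butane-1,3-dione F2. Dianion formation (LiN(i-Pr)2, 2.2 equiv) and acetylation of the terminal carbanion with N-methoxy-N-methylacetamide should give the branched triketone 1-[4,6-bis(methoxymethoxy)-7-(2-methylbut-3-en-2-yl)benzofuran-2-yl]-2-(3-methylbut-2-enyl)hexane-1,3,5-trione F3. Aqueous KOH should then add the terminal methyl carbon to the aryl ketone and, after dehydration, return the route to 15.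

**Step 8.** Acid strong enough to protonate the trisubstituted alkene may also attack ring A once its C6 hydroxyl is free: cyclisation of the 2-methylbut-3-en-2-yl group onto that hydroxyl, or ipso-protonation with migration or loss of the allylic group. Capture of the tertiary cation by the solvent may also stall the pyran closure. The fallback separates the two events and closes the pyran without strong acid. It sets out from 15. N-(phenylseleno)phthalimide with a catalytic amount of camphorsulfonic acid (CH2Cl2, −78 → 0 °C) should effect selenoetherification of the trisubstituted alkene by the C8a hydroxyl and give racemic 5-[4,6-bis(methoxymethoxy)-7-(2-methylbut-3-en-2-yl)benzofuran-2-yl]-2,2-dimethyl-3-(phenylselanyl)chroman-7-ol F4. Radical deselenation (Bu3SnH, AIBN, toluene, 80 °C) should give 5-[4,6-bis(methoxymethoxy)-7-(2-methylbut-3-en-2-yl)benzofuran-2-yl]-2,2-dimethylchroman-7-ol F5. A brief treatment with HCl in MeOH at room temperature, which now only has to cleave the acetals, should lead to 17.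

**Step 3.** After the first [3,3] shift, a second shift of dienone 5 to the para carbon between the two acetal oxygens may outrun enolisation (poor ortho/para selectivity), and prolonged heating may isomerise the product. The fallback moves the rearrangement to the benzofuran stage, where the para position is a ring-fusion carbon. It sets out from 1. Alkylation of the most acidic, non-chelated hydroxyl with bromide 3 (K2CO3, 1 equiv, acetone, rt) should give 2,6-dihydroxy-4-(3-methylbut-2-enyloxy)benzaldehyde F6. Mono-protection (MOMCl, 1 equiv, i-Pr2NEt) should give 2-hydroxy-6-(methoxymethoxy)-4-(3-methylbut-2-enyloxy)benzaldehyde F7. Annulation with bromo ester 7 as in step 4 should give ethyl 4-(methoxymethoxy)-6-(3-methylbut-2-enyloxy)benzofuran-2-carboxylate F8. Claisen rearrangement (PhNEt2, 190 °C), expected to go to the less hindered C7 next to the ring oxygen, should give ethyl 6-hydroxy-4-(methoxymethoxy)-7-(2-methylbut-3-en-2-yl)benzofuran-2-carboxylate F9. Protection of the new phenol with MOMCl rejoins the route at 10.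

**Step 6.** The second deprotonation of 12 may occur in part at the C5 methylene instead of the methyl group, and proton transfer from the acidic product may consume dianion; the result would be regioisomeric acylation or incomplete conversion. The fallback alkylates last, so that no regiochemical choice arises. It sets out from 10 and 11. The dianion of the symmetrical diketone 11 (LiN(i-Pr)2, 2 equiv) is acylated by 10 to give 1-[4,6-bis(methoxymethoxy)-7-(2-methylbut-3-en-2-yl)benzofuran-2-yl]hexane-1,3,5-trione F10. Its trianion (LiN(i-Pr)2, 3.3 equiv, THF, 0 °C) should be alkylated at the terminal carbon by bromide 3, which rejoins the route at 13.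

## Further compounds

F1 | step 7 | 1-[4,6-bis(methoxymethoxy)-7-(2-methylbut-3-en-2-yl)benzofuran-2-yl]butane-1,3-dione | C=CC(C)(C)c1c(OCOC)cc(OCOC)c2cc(C(=O)CC(C)=O)oc12
F2 | step 7 | 1-[4,6-bis(methoxymethoxy)-7-(2-methylbut-3-en-2-yl)benzofuran-2-yl]-2-(3-methylbut-2-enyl)butane-1,3-dione | C=CC(C)(C)c1c(OCOC)cc(OCOC)c2cc(C(=O)C(CC=C(C)C)C(C)=O)oc12
F3 | step 7 | 1-[4,6-bis(methoxymethoxy)-7-(2-methylbut-3-en-2-yl)benzofuran-2-yl]-2-(3-methylbut-2-enyl)hexane-1,3,5-trione | C=CC(C)(C)c1c(OCOC)cc(OCOC)c2cc(C(=O)C(CC=C(C)C)C(=O)CC(C)=O)oc12
F4 | step 8 | 5-[4,6-bis(methoxymethoxy)-7-(2-methylbut-3-en-2-yl)benzofuran-2-yl]-2,2-dimethyl-3-(phenylselanyl)chroman-7-ol (racemic) | C=CC(C)(C)c1c(OCOC)cc(OCOC)c2cc(-c3cc(O)cc4c3CC([Se]c5ccccc5)C(C)(C)O4)oc12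
F5 | step 8 | 5-[4,6-bis(methoxymethoxy)-7-(2-methylbut-3-en-2-yl)benzofuran-2-yl]-2,2-dimethylchroman-7-ol | C=CC(C)(C)c1c(OCOC)cc(OCOC)c2cc(-c3cc(O)cc4c3CCC(C)(C)O4)oc12
F6 | step 3 | 2,6-dihydroxy-4-(3-methylbut-2-enyloxy)benzaldehyde | O=Cc1c(O)cc(OCC=C(C)C)cc1O
F7 | step 3 | 2-hydroxy-6-(methoxymethoxy)-4-(3-methylbut-2-enyloxy)benzaldehyde | O=Cc1c(O)cc(OCC=C(C)C)cc1OCOC
F8 | step 3 | ethyl 4-(methoxymethoxy)-6-(3-methylbut-2-enyloxy)benzofuran-2-carboxylate | CCOC(=O)c1cc2c(OCOC)cc(OCC=C(C)C)cc2o1
F9 | step 3 | ethyl 6-hydroxy-4-(methoxymethoxy)-7-(2-methylbut-3-en-2-yl)benzofuran-2-carboxylate | CCOC(=O)c1cc2c(OCOC)cc(O)c(C(C)(C)C=C)c2o1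
F10 | step 6 | 1-[4,6-bis(methoxymethoxy)-7-(2-methylbut-3-en-2-yl)benzofuran-2-yl]hexane-1,3,5-trione | C=CC(C)(C)c1c(OCOC)cc(OCOC)c2cc(C(=O)CC(=O)CC(C)=O)oc12
A1 | alternative 1 | 4,6-bis(tert-butyldimethylsilyloxy)-2-[7-(tert-butyldimethylsilyloxy)-2,2-dimethylchroman-5-yl]-7-(2-methylbut-3-en-2-yl)benzofuran | C=CC(C)(C)c1c(O[Si](C)(C)C(C)(C)C)cc(O[Si](C)(C)C(C)(C)C)c2cc(-c3cc(O[Si](C)(C)C(C)(C)C)cc4c3CCC(C)(C)O4)oc12
A2 | alternative 1 | 2-[3,5-bis(tert-butyldimethylsilyloxy)-2-(2-methylbut-3-en-2-yl)phenoxy]-2-[7-(tert-butyldimethylsilyloxy)-2,2-dimethylchroman-5-yl]acetaldehyde (racemic) | C=CC(C)(C)c1c(OC(C=O)c2cc(O[Si](C)(C)C(C)(C)C)cc3c2CCC(C)(C)O3)cc(O[Si](C)(C)C(C)(C)C)cc1O[Si](C)(C)C(C)(C)C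
A3 | alternative 2 | 5-bromo-2,2-dimethyl-7-(triisopropylsilyloxy)chroman | CC1(C)CCc2c(Br)cc(O[Si](C(C)C)(C(C)C)C(C)C)cc2O1
A4 | alternative 2 | 4-[2,6-dibromo-4-(triisopropylsilyloxy)phenyl]-2-methylbutan-2-ol | CC(C)(O)CCc1c(Br)cc(O[Si](C(C)C)(C(C)C)C(C)C)cc1Br
A5 | alternative 3 | 2-[2,2-dimethyl-7-(triisopropylsilyloxy)chroman-5-yl]-7-(2-methylbut-3-en-2-yl)benzofuran-4,6-diol | C=CC(C)(C)c1c(O)cc(O)c2cc(-c3cc(O[Si](C(C)C)(C(C)C)C(C)C)cc4c3CCC(C)(C)O4)oc12
A6 | alternative 3 | methyl 2-(4,4-dimethyl-2-oxohex-5-en-3-yl)-5-[2,2-dimethyl-7-(triisopropylsilyloxy)chroman-5-yl]furan-3-carboxylate (racemic) | COC(=O)c1cc(-c2cc(O[Si](C(C)C)(C(C)C)C(C)C)cc3c2CCC(C)(C)O3)oc1C(C(C)=O)C(C)(C)C=C
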